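Ring B (the acetoxy-cyclohexane, C5–C10 in clerodane numbering; C5 carries the lactone CH2, C9 a methyl and C11) is treated as a masked cyclohexene. Its two quaternary carbons each sit on a bond, C5–C6 and C9–C10, that one Diels–Alder reaction can form. The key step is an intramolecular Diels–Alder reaction of an (E)-2-ethoxy-1,3-diene (C6–C9) with an (E)-enone (C5=C10). Both are tethered through the 2,3-disubstituted furan, so ring B and the seven-membered ring C close together, and C5, C9 and C10 are set from the single tether stereocentre C1. Ring A and the unsaturated lactone follow by carbonylative lactonization and ring-closing metathesis.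

Key step: step 17

Remark on locants: C1–C20 follow the clerodane skeleton (ring A = C1–C5, C10; ring B = C5–C10; C11; C12 = ketone carbon; furan C13–C16 with C16 bonded to C1; C17 on C8; C18 = lactone carbonyl on C4; C19 = OCH2 on C5; C20 on C9). α is the face of ring B that carries C19 and C20.

Remark on the chemistry: lactol 18 is used as the mixture of anomers, and aldehyde 22 is used crude because C1 is epimerizable.

Step 1
Reactants: 1 ethyl 2-methyl-3-oxobutanoate
Product: 2 ethyl (E)-2-methyl-3-(trifluoromethylsulfonyloxy)but-2-enoate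
Conditions: Tf2O, aq. Me4NOH, hexanes, 5 °C
Reagents that add atoms: trifluoromethanesulfonic anhydride, O=S(=O)(OS(=O)(=O)C(F)(F)F)C(F)(F)F
Why: Biphasic enol triflation of a β-keto ester; with the non-chelating ammonium counter-ion the enolate should react in its extended form, so OTf ends trans to the ester (E), which fixes the later diene geometry (C11 trans to C7).

Step 2
Reactants: 2 ethyl (E)-2-methyl-3-(trifluoromethylsulfonyloxy)but-2-enoate
Product: 3 (E)-4-hydroxy-3-methylbut-2-en-2-yl trifluoromethanesulfonate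
Conditions: iBu2AlH, CH2Cl2, −78 °C
Reagents that add atoms: none
Why: Hydride reduction of the conjugated ester to the allylic alcohol; the enol triflate is inert to iBu2AlH at low temperature.

Step 3
Reactants: 3 (E)-4-hydroxy-3-methylbut-2-en-2-yl trifluoromethanesulfonate
Product: 4 (E)-4-bromo-3-methylbut-2-en-2-yl trifluoromethanesulfonate
Conditions: CBr4, PPh3, CH2Cl2, 0 °C
Reagents that add atoms: carbon tetrabromide, BrC(Br)(Br)Br
Why: Appel bromination of the primary allylic alcohol under neutral conditions, leaving alkene geometry and triflate untouched.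

Step 4
Reactants: 5 dimethyl 3-oxopentanedioate; 6 chloroacetaldehyde
Product: 7 methyl 2-(2-methoxy-2-oxoethyl)furan-3-carboxylate
Conditions: pyridine, H2O, 50 °C
Reagents that add atoms: none
Why: Feist–Benary furan synthesis (aldol of the active methylene, O-alkylation by chloride displacement, dehydration); only the ketone oxygen can close the ring, so the 2-alkyl-3-carboxylate pattern is fixed.

Step 5
Reactants: 7 methyl 2-(2-methoxy-2-oxoethyl)furan-3-carboxylate
Product: 8 2-[3-(methoxycarbonyl)furan-2-yl]acetic acid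
Conditions: LiOH (1.0 equiv), THF/H2O, 0 °C; then aq. HCl
Reagents that add atoms: lithium hydroxide, [Li+].[OH-]
Why: Saponification with one equivalent of hydroxide should take the unhindered, non-conjugated aliphatic ester well before the furan-conjugated one.

Step 6
Reactants: 8 2-[3-(methoxycarbonyl)furan-2-yl]acetic acid; 9 (R)-4-benzyloxazolidin-2-one
Product: 11 methyl 2-{2-[(R)-4-benzyl-2-oxooxazolidin-3-yl]-2-oxoethyl}furan-3-carboxylate, via mixed pivalic anhydride 10 (not isolated)
Conditions: PivCl, Et3N, THF, −20 °C; then 9, LiCl, rt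
Reagents that add atoms: pivaloyl chloride, CC(C)(C)C(=O)Cl
Why: N-acylation of the Evans oxazolidinone through the mixed anhydride (LiCl/Et3N protocol); the hindered pivaloyl carbonyl directs attack to the arylacetyl carbonyl.

Step 7
Reactants: 11 methyl 2-{2-[(R)-4-benzyl-2-oxooxazolidin-3-yl]-2-oxoethyl}furan-3-carboxylate; 12 acrolein
Product: 14 (R)-4-benzyl-3-{(2S,3S)-3-hydroxy-2-[3-(methoxycarbonyl)furan-2-yl]pent-4-enoyl}oxazolidin-2-one, via Z dibutylboron enolate 13 (not isolated)
Conditions: Bu2BOTf, iPr2NEt, CH2Cl2, −78 °C; then 12, −78 → 0 °C; pH 7 buffer, MeOH, H2O2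
Reagents that add atoms: dibutylboron trifluoromethanesulfonate, CCCCB(CCCC)OS(=O)(=O)C(F)(F)F
Why: Evans syn aldol; the Z boron enolate adds to acrolein through a Zimmerman–Traxler chair on the face away from the benzyl group of the (R)-auxiliary, setting C1 and C2 (both S) in the syn relationship ring A needs.

Step 8
Reactants: 14 aldol adduct
Product: 15 (R)-4-benzyl-3-{(2S,3S)-3-(tert-butyldimethylsilyloxy)-2-[3-(methoxycarbonyl)furan-2-yl]pent-4-enoyl}oxazolidin-2-one
Conditions: TBSOTf, 2,6-lutidine, CH2Cl2, −78 → 0 °C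
Reagents that add atoms: tert-butyldimethylsilyl trifluoromethanesulfonate, CC(C)(C)[Si](C)(C)OS(=O)(=O)C(F)(F)F
Why: Silylation of the secondary allylic alcohol blocks retro-aldol cleavage and protects C2–OH until the last step.

Step 9
Reactants: 15 silylated aldol adduct
Product: 17 (S)-7-[(S)-1-(tert-butyldimethylsilyloxy)prop-2-en-1-yl]-6,7-dihydro-4H-furo[3,2-c]pyran-4-one, via hydroxy ester 16 (not isolated)
Conditions: NaBH4, THF/H2O, 0 °C → rt
Reagents that add atoms: none
Why: Reductive cleavage of the N-acyl oxazolidinone by borohydride in wet THF spares the furoate, and the liberated alkoxide lactonizes onto the neighbouring ester (six-membered ring), differentiating C10–O from C12.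

Step 10
Reactants: 17 furopyranone
Product: 18 (7S)-7-[(S)-1-(tert-butyldimethylsilyloxy)prop-2-en-1-yl]-6,7-dihydro-4H-furo[3,2-c]pyran-4-ol (both anomers)
Conditions: iBu2AlH, CH2Cl2, −78 °C
Reagents that add atoms: none
Why: Partial reduction of the lactone; the tetrahedral aluminate is stable at −78 °C and gives the lactol on work-up.

Step 11
Reactants: 18 lactol
Product: 19 (2S,3S)-3-(tert-butyldimethylsilyloxy)-2-[3-(1,3-dithian-2-yl)furan-2-yl]pent-4-en-1-ol
Conditions: HS(CH2)3SH, BF3·OEt2, CH2Cl2, −40 °C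
Reagents that add atoms: propane-1,3-dithiol, SCCCS
Why: Lewis-acid dithioacetalization of the lactol (a masked hydroxy aldehyde); the dithiane is the acyl-anion equivalent for C12 and later keeps C11–H from enolizing.

Step 12
Reactants: 19 hydroxy dithiane; 4 (E)-4-bromo-3-methylbut-2-en-2-yl trifluoromethanesulfonate
Product: 21 (2S,3S)-3-(tert-butyldimethylsilyloxy)-2-(3-{2-[(E)-2-methyl-3-(trifluoromethylsulfonyloxy)but-2-en-1-yl]-1,3-dithian-2-yl}furan-2-yl)pent-4-en-1-ol, via dilithio dianion 20 (not isolated)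
Conditions: n-BuLi (2.1 equiv), THF, −78 → −30 °C; then 4, −78 °C
Reagents that add atoms: n-butyllithium, [Li]CCCC
Why: Corey–Seebach alkylation; the soft 2-lithio-1,3-dithiane carbon of the dianion displaces the primary allylic bromide by SN2 with retention of the E alkene and should not attack the enol triflate at −78 °C.

Step 13
Reactants: 21 alkylated dithiane alcohol
Product: 22 (2S,3S)-3-(tert-butyldimethylsilyloxy)-2-(3-{2-[(E)-2-methyl-3-(trifluoromethylsulfonyloxy)but-2-en-1-yl]-1,3-dithian-2-yl}furan-2-yl)pent-4-enal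
Conditions: SO3·pyridine, DMSO, iPr2NEt, CH2Cl2, 0 °C
Reagents that add atoms: none
Why: Parikh–Doering oxidation, mild enough to spare the dithiane sulfur and to limit epimerization at the α-aryl centre C1.

Step 14
Reactants: 22 aldehyde; 23 1-(triphenylphosphoranylidene)propan-2-one
Product: 25 (3Z,5S,6S)-6-(tert-butyldimethylsilyloxy)-3-iodo-5-(3-{2-[(E)-2-methyl-3-(trifluoromethylsulfonyloxy)but-2-en-1-yl]-1,3-dithian-2-yl}furan-2-yl)octa-3,7-dien-2-one, via iodo ylide 24 (not isolated)
Conditions: 23, N-iodosuccinimide, CH2Cl2, −20 °C; then 22, rt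
Reagents that add atoms: N-iodosuccinimide, O=C1CCC(=O)N1I
Why: Wittig reaction of a stabilized α-iodo ylide made in the flask; as with stabilized ylides in general the acyl group ends trans to C1, giving the Z α-iodo enone.

Step 15
Reactants: 25 α-iodo enone; 26 (tributylstannyl)methanol
Product: 27 (3E,5S,6S)-6-(tert-butyldimethylsilyloxy)-3-(hydroxymethyl)-5-(3-{2-[(E)-2-methyl-3-(trifluoromethylsulfonyloxy)but-2-en-1-yl]-1,3-dithian-2-yl}furan-2-yl)octa-3,7-dien-2-one
Conditions: Pd2(dba)3, AsPh3, CuI, THF, 40 °C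
Reagents that add atoms: none
Why: Stille hydroxymethylation with retention of alkene geometry; oxidative addition of zerovalent palladium to the activated vinyl iodide should be far faster than to the hindered tetrasubstituted enol triflate in the absence of chloride.

Step 16
Reactants: 27 hydroxymethyl enone
Product: 28 (3E,5S,6S)-6-(tert-butyldimethylsilyloxy)-5-(3-{2-[(E)-2-methyl-3-(trifluoromethylsulfonyloxy)but-2-en-1-yl]-1,3-dithian-2-yl}furan-2-yl)-3-[(triethylsilyloxy)methyl]octa-3,7-dien-2-one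
Conditions: TESCl, imidazole, CH2Cl2, 0 °C
Reagents that add atoms: chlorotriethylsilane, CC[Si](Cl)(CC)CC
Why: Silylation of the primary alcohol prevents retro-aldol loss of C19 after the cycloaddition; the TES group is later removed together with the enol ether.

Step 17
Reactants: 28 enone enol triflate; 29 tributyl(1-ethoxyvinyl)stannane
Product: 31 Diels–Alder adduct (ring B: C5–C10 with 7-ethoxy-Δ7 enol ether and 8-methyl; ring C: C9–C11H2–C12(1,3-dithiane)–furan–C1–C10, trans-fused to ring B; 5β-acetyl, 5α-CH2OSiEt3, 9α-CH3, 10β-H, 1α-H, C1 carrying (S)-CH(OTBS)CH=CH2), via ethoxydiene triene 30 (not isolated)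
Conditions: Pd(PPh3)4, LiCl, 1,4-dioxane, 80 °C; then toluene (2 mM), BHT, 130 °C
Reagents that add atoms: none
Why: Stille coupling replaces the enol triflate by the 1-ethoxyvinyl group with retention, unveiling the (E)-2-ethoxy-1,3-diene 30, which on heating should undergo a concerted, asynchronous intramolecular Diels–Alder reaction with the (E)-enone (closest precedent: thermal type 1 IMDA reactions of 2-alkoxy or 2-silyloxy dienes tethered to enones). Ring B closes by the [4+2] cycloaddition itself (bonds C5–C6 and C9–C10), and the seven-membered ring C closes in the fused mode as the tether ring, the furan and the dithiane (gem-disubstituent effect) restricting the tether. The trans B/C fusion at C9/C10 follows from the E diene reacting through the transition state with the acetyl group endo, and the C5 configuration (C19 cis to C1, acetyl cis to H-10) follows from suprafacial addition to the E enone. The absolute sense is controlled by C1: allylic 1,3-strain with the cis CH2OSiEt3 group places H-1 in the enone plane, so the tethered diene adds to the alkene face that carries the furan. The step needs endo selectivity and must outrun the 1,5-hydrogen shift of the cis-methyl diene, which the donor-activated diene and the moderate temperature are meant to secure; regiochemistry is fixed by the tether.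

Step 18
Reactants: 31 Diels–Alder adduct
Product: 32 enol triflate (as 31, with 5β-[1-(trifluoromethylsulfonyloxy)vinyl] in place of acetyl)
Conditions: KN(SiMe3)2, PhNTf2, THF, −78 °C
Reagents that add atoms: N-phenylbis(trifluoromethanesulfonimide), O=S(=O)(N(c1ccccc1)S(=O)(=O)C(F)(F)F)C(F)(F)F
Why: Kinetic enolization and O-triflation at the only enolizable position (the acetyl methyl; C5 is quaternary, C12 is masked, C7 is an enol ether).

Step 19
Reactants: 32 enol triflate
Product: 33 hydroxy ketone (7-oxo, 8α-methyl/8β-H, 5α-CH2OH, 5β-[1-(trifluoromethylsulfonyloxy)vinyl]; C2–OTBS and dithiane retained)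
Conditions: aq. HCl (0.5 M), THF, 0 °C → rt
Reagents that add atoms: water, O
Why: Acid hydrolysis of the enol ether with axial protonation at C8 from the β face (anti to the axial C20 methyl), which is also the thermodynamically preferred equatorial 8α-methyl epimer; the primary TES ether is cleaved while the secondary TBS ether, dithiane and enol triflate should survive.

Step 20
Reactants: 33 hydroxy ketone
Product: 34 diol (7β-OH equatorial, 19-OH; otherwise as 33)
Conditions: Me4NBH(OAc)3, AcOH/MeCN, −20 °C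
Reagents that add atoms: none
Why: Hydroxyl-directed reduction of the Evans–Saksena type; the axial C19–OH exchanges onto boron and delivers hydride to the 1,3-diaxial α face of C7, giving the 7β alcohol, and ketones without a nearby hydroxyl are not reduced by this reagent.

Step 21
Reactants: 34 diol
Product: 35 spiro α-methylene-γ-butyrolactone at C5 (C4(=CH2)–C18(=O)–O–C19H2; 7β-OH; C2–OTBS, dithiane and C2 vinyl retained)
Conditions: Pd(PPh3)4, CO (1 atm), Et3N, DMF, 60 °C
Reagents that add atoms: carbon monoxide, [C-]#[O+]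
Why: Palladium-catalysed carbonylative lactonization (oxidative addition into the enol triflate, CO insertion, capture of the acylpalladium by the C19 hydroxyl in a five-membered ring); the C7 hydroxyl cannot reach.

Step 22
Reactants: 35 hydroxy methylene lactone
Product: 36 7β-acetate of 35
Conditions: Ac2O, pyridine, DMAP, CH2Cl2, rt
Reagents that add atoms: acetic anhydride, CC(=O)OC(C)=O
Why: Standard acylation of the only free hydroxyl.

Step 23
Reactants: 36 acetate
Product: 37 ring-closed tetracycle (target skeleton with C2–OTBS and C12 as 1,3-dithiane)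
Conditions: second-generation Grubbs catalyst RuCl2(=CHPh)(PCy3)(H2IMes), toluene, 90 °C
Reagents that add atoms: none
Why: Ring-closing metathesis; the ruthenium carbene loads on the monosubstituted C2 vinyl group and closes six-membered ring A onto the 1,1-disubstituted lactone alkene, releasing ethylene and giving the C3=C4 bond conjugated to the lactone.

Step 24
Reactants: 37 dithiane
Product: 38 2-O-TBS ether of the target (C12 ketone)
Conditions: PhI(OCOCF3)2, MeCN/H2O, 0 °C
Reagents that add atoms: water, O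
Why: Oxidative dithiane hydrolysis with a hypervalent iodine reagent (Stork conditions), fast for an aryl-substituted dithiane and expected to spare alkene, acetate, lactone and silyl ether.

Step 25
Reactants: 38 2-O-TBS ether
Product: 39 target CNP0182929.2
Conditions: HF·pyridine, pyridine, THF, 0 °C → rt
Reagents that add atoms: none
Why: Fluoride desilylation of the secondary TBS ether under buffered conditions that leave acetate and lactone intact.

Compound list
1 | ethyl 2-methyl-3-oxobutanoate | CCOC(=O)C(C)C(C)=O | starting material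
2 | ethyl (E)-2-methyl-3-(trifluoromethylsulfonyloxy)but-2-enoate | CCOC(=O)/C(C)=C(C)/OS(=O)(=O)C(F)(F)F | intermediate
3 | (E)-4-hydroxy-3-methylbut-2-en-2-yl trifluoromethanesulfonate | OC/C(C)=C(C)/OS(=O)(=O)C(F)(F)F | intermediate
4 | (E)-4-bromo-3-methylbut-2-en-2-yl trifluoromethanesulfonate | BrC/C(C)=C(C)/OS(=O)(=O)C(F)(F)F | intermediate
5 | dimethyl 3-oxopentanedioate | COC(=O)CC(=O)CC(=O)OC | starting material
6 | chloroacetaldehyde (aqueous solution) | ClCC=O | starting material
7 | methyl 2-(2-methoxy-2-oxoethyl)furan-3-carboxylate | COC(=O)Cc1occc1C(=O)OC | intermediate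
8 | 2-[3-(methoxycarbonyl)furan-2-yl]acetic acid | OC(=O)Cc1occc1C(=O)OC | intermediate
9 | (R)-4-benzyloxazolidin-2-one | O=C1N[C@H](Cc2ccccc2)CO1 | starting material
10 | 2-[3-(methoxycarbonyl)furan-2-yl]acetic pivalic anhydride | COC(=O)c1ccoc1CC(=O)OC(=O)C(C)(C)C | intermediate (not isolated)
11 | methyl 2-{2-[(R)-4-benzyl-2-oxooxazolidin-3-yl]-2-oxoethyl}furan-3-carboxylate | COC(=O)c1ccoc1CC(=O)N1C(=O)OC[C@H]1Cc1ccccc1 | intermediate
12 | acrolein | C=CC=O | starting material
13 | Z dibutylboron enolate of 11 | CCCCB(CCCC)O/C(=C\c1occc1C(=O)OC)N1C(=O)OC[C@H]1Cc1ccccc1 | intermediate (not isolated)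
14 | (R)-4-benzyl-3-{(2S,3S)-3-hydroxy-2-[3-(methoxycarbonyl)furan-2-yl]pent-4-enoyl}oxazolidin-2-one | C=C[C@H](O)[C@H](C(=O)N1C(=O)OC[C@H]1Cc1ccccc1)c1occc1C(=O)OC | intermediate
15 | (R)-4-benzyl-3-{(2S,3S)-3-(tert-butyldimethylsilyloxy)-2-[3-(methoxycarbonyl)furan-2-yl]pent-4-enoyl}oxazolidin-2-one | C=C[C@H](O[Si](C)(C)C(C)(C)C)[C@H](C(=O)N1C(=O)OC[C@H]1Cc1ccccc1)c1occc1C(=O)OC | intermediate
16 | methyl 2-[(2S,3S)-3-(tert-butyldimethylsilyloxy)-1-hydroxypent-4-en-2-yl]furan-3-carboxylate | C=C[C@H](O[Si](C)(C)C(C)(C)C)[C@H](CO)c1occc1C(=O)OC | intermediate (not isolated)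
17 | (S)-7-[(S)-1-(tert-butyldimethylsilyloxy)prop-2-en-1-yl]-6,7-dihydro-4H-furo[3,2-c]pyran-4-one | C=C[C@H](O[Si](C)(C)C(C)(C)C)[C@@H]1COC(=O)c2ccoc21 | intermediate
18 | (7S)-7-[(S)-1-(tert-butyldimethylsilyloxy)prop-2-en-1-yl]-6,7-dihydro-4H-furo[3,2-c]pyran-4-ol, both anomers | C=C[C@H](O[Si](C)(C)C(C)(C)C)[C@@H]1COC(O)c2ccoc21 | intermediate
19 | (2S,3S)-3-(tert-butyldimethylsilyloxy)-2-[3-(1,3-dithian-2-yl)furan-2-yl]pent-4-en-1-ol | C=C[C@H](O[Si](C)(C)C(C)(C)C)[C@H](CO)c1occc1C1SCCCS1 | intermediate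
20 | dilithio dianion of 19 (lithium alkoxide, 2-lithio-1,3-dithiane) | C=C[C@H](O[Si](C)(C)C(C)(C)C)[C@H](CO[Li])c1occc1C1([Li])SCCCS1 | intermediate (not isolated)
21 | (2S,3S)-3-(tert-butyldimethylsilyloxy)-2-(3-{2-[(E)-2-methyl-3-(trifluoromethylsulfonyloxy)but-2-en-1-yl]-1,3-dithian-2-yl}furan-2-yl)pent-4-en-1-ol | C=C[C@H](O[Si](C)(C)C(C)(C)C)[C@H](CO)c1occc1C1(C/C(C)=C(C)/OS(=O)(=O)C(F)(F)F)SCCCS1 | intermediate
22 | (2S,3S)-3-(tert-butyldimethylsilyloxy)-2-(3-{2-[(E)-2-methyl-3-(trifluoromethylsulfonyloxy)but-2-en-1-yl]-1,3-dithian-2-yl}furan-2-yl)pent-4-enal | C=C[C@H](O[Si](C)(C)C(C)(C)C)[C@H](C=O)c1occc1C1(C/C(C)=C(C)/OS(=O)(=O)C(F)(F)F)SCCCS1 | intermediate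
23 | 1-(triphenylphosphoranylidene)propan-2-one | CC(=O)C=P(c1ccccc1)(c1ccccc1)c1ccccc1 | starting material
24 | 1-iodo-1-(triphenylphosphoranylidene)propan-2-one | CC(=O)C(I)=P(c1ccccc1)(c1ccccc1)c1ccccc1 | intermediate (not isolated)
25 | (3Z,5S,6S)-6-(tert-butyldimethylsilyloxy)-3-iodo-5-(3-{2-[(E)-2-methyl-3-(trifluoromethylsulfonyloxy)but-2-en-1-yl]-1,3-dithian-2-yl}furan-2-yl)octa-3,7-dien-2-one | C=C[C@H](O[Si](C)(C)C(C)(C)C)[C@H](/C=C(\I)C(C)=O)c1occc1C1(C/C(C)=C(C)/OS(=O)(=O)C(F)(F)F)SCCCS1 | intermediate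
26 | (tributylstannyl)methanol | CCCC[Sn](CCCC)(CCCC)CO | starting material
27 | (3E,5S,6S)-6-(tert-butyldimethylsilyloxy)-3-(hydroxymethyl)-5-(3-{2-[(E)-2-methyl-3-(trifluoromethylsulfonyloxy)but-2-en-1-yl]-1,3-dithian-2-yl}furan-2-yl)octa-3,7-dien-2-one | C=C[C@H](O[Si](C)(C)C(C)(C)C)[C@H](/C=C(\CO)C(C)=O)c1occc1C1(C/C(C)=C(C)/OS(=O)(=O)C(F)(F)F)SCCCS1 | intermediate
28 | triethylsilyl ether of 27 | C=C[C@H](O[Si](C)(C)C(C)(C)C)[C@H](/C=C(\CO[Si](CC)(CC)CC)C(C)=O)c1occc1C1(C/C(C)=C(C)/OS(=O)(=O)C(F)(F)F)SCCCS1 | intermediate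
29 | tributyl(1-ethoxyvinyl)stannane | CCCC[Sn](CCCC)(CCCC)C(=C)OCC | starting material
30 | triene: as 28 with the (E)-4-ethoxy-2,3-dimethylpenta-2,4-dien-1-yl group on the dithiane carbon | C=C[C@H](O[Si](C)(C)C(C)(C)C)[C@H](/C=C(\CO[Si](CC)(CC)CC)C(C)=O)c1occc1C1(C/C(C)=C(C)/C(=C)OCC)SCCCS1 | intermediate (not isolated)
31 | Diels–Alder adduct (7-ethoxy-Δ7, 8-methyl, 5β-acetyl, 5α-CH2OSiEt3, 9α-CH3, 10β-H, trans B/C, C12 dithiane, C1 with (S)-CH(OTBS)CH=CH2) | CCOC1=C(C)[C@]2(C)CC4(SCCCS4)c3ccoc3[C@H]([C@@H](O[Si](C)(C)C(C)(C)C)C=C)[C@H]2[C@](CO[Si](CC)(CC)CC)(C(C)=O)C1 | intermediate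
32 | enol triflate of 31 (5β-[1-(trifluoromethylsulfonyloxy)vinyl]) | CCOC1=C(C)[C@]2(C)CC4(SCCCS4)c3ccoc3[C@H]([C@@H](O[Si](C)(C)C(C)(C)C)C=C)[C@H]2[C@](CO[Si](CC)(CC)CC)(C(=C)OS(=O)(=O)C(F)(F)F)C1 | intermediate
33 | 7-oxo-8α-methyl hydroxy ketone (19-OH free, enol triflate at C4) | O=C1[C@@H](C)[C@]2(C)CC4(SCCCS4)c3ccoc3[C@H]([C@@H](O[Si](C)(C)C(C)(C)C)C=C)[C@H]2[C@](CO)(C(=C)OS(=O)(=O)C(F)(F)F)C1 | intermediate
34 | 7β,19-diol (enol triflate at C4) | O[C@@H]1[C@@H](C)[C@]2(C)CC4(SCCCS4)c3ccoc3[C@H]([C@@H](O[Si](C)(C)C(C)(C)C)C=C)[C@H]2[C@](CO)(C(=C)OS(=O)(=O)C(F)(F)F)C1 | intermediate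
35 | 7β-hydroxy spiro α-methylene-γ-butyrolactone | O[C@@H]1[C@@H](C)[C@]2(C)CC4(SCCCS4)c3ccoc3[C@H]([C@@H](O[Si](C)(C)C(C)(C)C)C=C)[C@H]2[C@@]5(COC(=O)C5=C)C1 | intermediate
36 | 7β-acetate of 35 | CC(=O)O[C@@H]1[C@@H](C)[C@]2(C)CC4(SCCCS4)c3ccoc3[C@H]([C@@H](O[Si](C)(C)C(C)(C)C)C=C)[C@H]2[C@@]5(COC(=O)C5=C)C1 | intermediate
37 | target skeleton with 2α-OTBS and C12 as 1,3-dithiane | CC(=O)O[C@H]1C[C@@]23COC(=O)C2=C[C@H](O[Si](C)(C)C(C)(C)C)[C@H]2c4occc4C5(SCCCS5)C[C@@](C)([C@@H]1C)[C@@H]23 | intermediate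
38 | 2-O-tert-butyldimethylsilyl ether of the target | CC(=O)O[C@H]1C[C@@]23COC(=O)C2=C[C@H](O[Si](C)(C)C(C)(C)C)[C@H]2c4occc4C(=O)C[C@@](C)([C@@H]1C)[C@@H]23 | intermediate
39 | CNP0182929.2: (1S,2S,5S,7S,8S,9R,10R) 7β-acetoxy-2α-hydroxy-12-oxo-16→1-cycloclerod-3-en-18,19-olide with the C13–C16 furan | CC(=O)O[C@H]1C[C@@]23COC(=O)C2=C[C@H](O)[C@H]2c4occc4C(=O)C[C@@](C)([C@@H]1C)[C@@H]23 | target

Total step count: 25. Longest linear sequence: 22 steps (steps 4–25, from 5 and 6); bromide 4 (steps 1–3) joins at step 12.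

Steps most likely to fail

Step 17. The tetrasubstituted diene terminus may react too slowly with the electronically mismatched enone, so that a 1,5-hydrogen shift of the cis-methyl diene or loss of endo selectivity takes over. The fallback sets out from 28 and returns at 37. Stille coupling of 28 with tributyl(vinyl)stannane would give the 7-deoxy triene F1, whose unpolarized diene tolerates Lewis acid. Me2AlCl-promoted intramolecular Diels–Alder reaction (CH2Cl2, −40 → 0 °C) would give the Δ7 adduct F2. Triflation as in step 18 gives enol triflate F3, PPTS/MeOH frees the primary alcohol F4, carbonylative lactonization as in step 21 gives the methylene lactone F5, and metathesis as in step 23 gives the ring A/B/C diene F6. Hydroboration (BH3·SMe2, then Me3NO) should add boron to C7 and hydrogen to C8 from the β face, opposite the axial C19 and C20 groups, giving the 7β-alcohol F7, which is acetylated to 37.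

Step 23. Ring closure onto the hindered, electron-poor 1,1-disubstituted alkene next to quaternary C5 may be slower than catalyst decomposition or dimerization through the vinyl group. The fallback sets out from 32 and returns at 37; it closes ring A before the lactone exists. Methoxycarbonylation of 32 (Pd(PPh3)4, CO, MeOH, Et3N) would give the open methyl acrylate F8, whose freely rotating ester should undergo metathesis more readily to the cyclohexene ester F9. Aqueous HCl then hydrolyses the enol ether, removes TES and lets the C19 hydroxyl lactonize onto the C18 ester, giving the keto lactone F10. NaBH4 (MeOH, −40 °C) should attack C7 equatorially to give the axial 7α-alcohol F11, and Mitsunobu inversion (PPh3, DIAD, AcOH) gives 37.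

Step 20. Facial selectivity may be poor if hydride delivery from the C19-bound boron (seven-membered transition state) does not outcompete undirected attack. The fallback sets out from 33 and returns at 36; it uses the intrinsic bias and then inverts. LiBH(sBu)3 (THF, −78 °C) should attack from the unhindered equatorial β side to give the 7α-alcohol F12. Carbonylative lactonization as in step 21 gives the 7α-hydroxy methylene lactone F13, and Mitsunobu reaction with acetic acid (PPh3, DIAD) installs the 7β-acetate with inversion, giving 36.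

Further compounds
F1 | step 17 | 7-deoxy triene (as 30 with a (E)-2,3-dimethylpenta-2,4-dien-1-yl group) | C=C[C@H](O[Si](C)(C)C(C)(C)C)[C@H](/C=C(\CO[Si](CC)(CC)CC)C(C)=O)c1occc1C1(C/C(C)=C(C)/C=C)SCCCS1
F2 | step 17 | Δ7 Diels–Alder adduct (as 31 without the ethoxy group) | C1=C(C)[C@]2(C)CC4(SCCCS4)c3ccoc3[C@H]([C@@H](O[Si](C)(C)C(C)(C)C)C=C)[C@H]2[C@](CO[Si](CC)(CC)CC)(C(C)=O)C1
F3 | step 17 | enol triflate of F2 | C1=C(C)[C@]2(C)CC4(SCCCS4)c3ccoc3[C@H]([C@@H](O[Si](C)(C)C(C)(C)C)C=C)[C@H]2[C@](CO[Si](CC)(CC)CC)(C(=C)OS(=O)(=O)C(F)(F)F)C1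
F4 | step 17 | 19-hydroxy enol triflate | C1=C(C)[C@]2(C)CC4(SCCCS4)c3ccoc3[C@H]([C@@H](O[Si](C)(C)C(C)(C)C)C=C)[C@H]2[C@](CO)(C(=C)OS(=O)(=O)C(F)(F)F)C1
F5 | step 17 | Δ7 spiro α-methylene lactone | C1=C(C)[C@]2(C)CC4(SCCCS4)c3ccoc3[C@H]([C@@H](O[Si](C)(C)C(C)(C)C)C=C)[C@H]2[C@@]5(COC(=O)C5=C)C1
F6 | step 17 | 7-deoxy-Δ7 tetracycle (2α-OTBS, C12 dithiane) | CC1=CC[C@@]23COC(=O)C2=C[C@H](O[Si](C)(C)C(C)(C)C)[C@H]2c4occc4C5(SCCCS5)C[C@]1(C)[C@@H]23
F7 | step 17 | 7β-alcohol (deacetyl 37) | O[C@H]1C[C@@]23COC(=O)C2=C[C@H](O[Si](C)(C)C(C)(C)C)[C@H]2c4occc4C5(SCCCS5)C[C@@](C)([C@@H]1C)[C@@H]23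
F8 | step 23 | methyl acrylate (as 32 with C(=CH2)CO2Me at C5) | CCOC1=C(C)[C@]2(C)CC4(SCCCS4)c3ccoc3[C@H]([C@@H](O[Si](C)(C)C(C)(C)C)C=C)[C@H]2[C@](CO[Si](CC)(CC)CC)(C(=C)C(=O)OC)C1
F9 | step 23 | ring A cyclohexene methyl ester (7-ethoxy enol ether, 19-OTES) | CCOC1=C(C)[C@]2(C)CC3(SCCCS3)c4ccoc4[C@@H]5[C@@H](O[Si](C)(C)C(C)(C)C)C=C(C(=O)OC)[C@](CO[Si](CC)(CC)CC)(C1)[C@@H]25
F10 | step 23 | 7-oxo lactone (2α-OTBS, C12 dithiane) | O=C1C[C@@]23COC(=O)C2=C[C@H](O[Si](C)(C)C(C)(C)C)[C@H]2c4occc4C5(SCCCS5)C[C@@](C)([C@@H]1C)[C@@H]23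
F11 | step 23 | 7α-alcohol (2α-OTBS, C12 dithiane) | O[C@@H]1C[C@@]23COC(=O)C2=C[C@H](O[Si](C)(C)C(C)(C)C)[C@H]2c4occc4C5(SCCCS5)C[C@@](C)([C@@H]1C)[C@@H]23
F12 | step 20 | 7α,19-diol enol triflate (C7 epimer of 34) | O[C@H]1[C@@H](C)[C@]2(C)CC4(SCCCS4)c3ccoc3[C@H]([C@@H](O[Si](C)(C)C(C)(C)C)C=C)[C@H]2[C@](CO)(C(=C)OS(=O)(=O)C(F)(F)F)C1
F13 | step 20 | 7α-hydroxy spiro α-methylene lactone (C7 epimer of 35) | O[C@H]1[C@@H](C)[C@]2(C)CC4(SCCCS4)c3ccoc3[C@H]([C@@H](O[Si](C)(C)C(C)(C)C)C=C)[C@H]2[C@@]5(COC(=O)C5=C)C1
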